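The benzene ring of the indole is disconnected at C5–C6. The key step exploits the substitution pattern of that ring, bromine on C4 and C6 and hydrogen on C5 and C7: a fully substituted N-tosylpyrrole carrying both methylthio groups, a 1-bromovinyl group at C3 (indole C4=C5) and a 2,2-dibromovinyl group at C2 (indole C7=C6) is a hexatriene through the pyrrole C2=C3 bond. In one operation, thermal 6π-electrocyclization closes the six-membered ring and loss of HBr across C5–C6 aromatizes it, leaving one bromine on C6 and the former vinylic bromine on C4. The triene is built from a 3-bromopyrrole-2-carbaldehyde; detosylation finishes the synthesis.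

Key step: step 7

Remark: 3-bromo-1H-pyrrole-2-carbaldehyde is taken as a purchasable building block; the labels C4 to C7a used for the key step follow indole numbering.

Step 1
Reactants: 1 3-bromo-1H-pyrrole-2-carbaldehyde; 2 dimethyl disulfide
Product: 4 3-bromo-4,5-bis(methylthio)-1H-pyrrole-2-carbaldehyde, via 3-bromo-5-(methylthio)-1H-pyrrole-2-carbaldehyde 3 (not isolated)
Conditions: MeSSMe (1.15 equiv), SO2Cl2 (1.1 equiv), CH2Cl2, −20 °C; then 1, −20 °C → rt
Reagents that add atoms: methanesulfenyl chloride, CSCl, made in the flask from dimethyl disulfide 2, CSSC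
Why: Electrophilic aromatic sulfenylation by MeSCl should take the only two free ring positions, C5 first and then C4, in parallel with the familiar 4,5-dihalogenation of pyrrole-2-carbaldehydes, while keeping SO2Cl2 limiting avoids ring chlorination.

Step 2
Reactants: 4 3-bromo-4,5-bis(methylthio)-1H-pyrrole-2-carbaldehyde; 5 p-toluenesulfonyl chloride
Product: 7 3-bromo-4,5-bis(methylthio)-1-tosyl-1H-pyrrole-2-carbaldehyde, via sodium 3-bromo-2-formyl-4,5-bis(methylthio)pyrrol-1-ide 6 (not isolated)
Conditions: NaH, DMF, 0 °C; then TsCl, 0 °C → rt
Reagents that add atoms: p-toluenesulfonyl chloride 5, Cc1ccc(cc1)S(Cl)(=O)=O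
Why: N-Sulfonylation of a pyrrolide, in which the 2-formyl group makes N–H acidic enough for complete deprotonation by NaH and the anion attacks TsCl at sulfur; the sulfonyl group is needed later to keep the aldehyde electrophilic and to lower pyrrole aromaticity.

Step 3
Reactants: 7 3-bromo-4,5-bis(methylthio)-1-tosyl-1H-pyrrole-2-carbaldehyde; 8 trimethylsilylacetylene
Product: 9 4,5-bis(methylthio)-1-tosyl-3-[(trimethylsilyl)ethynyl]-1H-pyrrole-2-carbaldehyde
Conditions: Pd(PPh3)2Cl2 (5 mol %), CuI (10 mol %), Et3N, THF, 60 °C, sealed tube
Reagents that add atoms: trimethylsilylacetylene 8, C#C[Si](C)(C)C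
Why: Sonogashira coupling, in which the C3–Br bond is activated for oxidative addition to zerovalent palladium by the ortho formyl and the N-sulfonyl group, and the methylthio groups on the electron-rich ring are expected to be spectators.

Step 4
Reactants: 9 4,5-bis(methylthio)-1-tosyl-3-[(trimethylsilyl)ethynyl]-1H-pyrrole-2-carbaldehyde; 10 carbon tetrabromide
Product: 11 2-(2,2-dibromovinyl)-4,5-bis(methylthio)-1-tosyl-3-[(trimethylsilyl)ethynyl]-1H-pyrrole
Conditions: CBr4 (2 equiv), PPh3 (4 equiv), CH2Cl2, 0 °C
Reagents that add atoms: carbon tetrabromide 10, BrC(Br)(Br)Br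
Why: Ramirez gem-dibromo-olefination (first stage of the Corey–Fuchs sequence), a Wittig reaction of Ph3P=CBr2 with an aldehyde that the N-tosyl group keeps electrophilic, run while the alkyne is still silyl-capped.

Step 5
Reactants: 11 2-(2,2-dibromovinyl)-4,5-bis(methylthio)-1-tosyl-3-[(trimethylsilyl)ethynyl]-1H-pyrrole
Product: 12 2-(2,2-dibromovinyl)-3-ethynyl-4,5-bis(methylthio)-1-tosyl-1H-pyrrole
Conditions: K2CO3 (0.2 equiv), MeOH/THF, 0 °C
Reagents that add atoms: none
Why: Base-catalysed methanolysis of the C(sp)–Si bond (protodesilylation) is mild enough for the gem-dibromoalkene and for the N-tosyl group, which is no longer labilised by a 2-formyl group because the olefination was placed first.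

Step 6
Reactants: 12 2-(2,2-dibromovinyl)-3-ethynyl-4,5-bis(methylthio)-1-tosyl-1H-pyrrole; 13 hydrogen bromide
Product: 14 3-(1-bromovinyl)-2-(2,2-dibromovinyl)-4,5-bis(methylthio)-1-tosyl-1H-pyrrole
Conditions: HBr (33% in AcOH, 1.2 equiv), Et4NBr, BHT (cat.), CH2Cl2, 0 °C, dark
Reagents that add atoms: hydrogen bromide 13, Br
Why: Markovnikov ionic hydrobromination of a terminal heteroaryl alkyne, in which the pyrrole ring stabilises positive charge on the internal carbon so that bromide adds there, the electron-poor dibromoalkene does not add HBr, and no formyl group remains to divert the cation towards hydration; as an addition it leaves no co-product.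

Step 7
Reactants: 14 3-(1-bromovinyl)-2-(2,2-dibromovinyl)-4,5-bis(methylthio)-1-tosyl-1H-pyrrole
Product: 16 4,6-dibromo-2,3-bis(methylthio)-1-tosyl-1H-indole, via 4,6,6-tribromo-2,3-bis(methylthio)-1-tosyl-5,6-dihydro-1H-indole 15 (not isolated)
Conditions: K2CO3 (powdered, 3 equiv), BHT (cat.), degassed o-xylene, 140 °C, dark
Reagents that add atoms: none
Why: The pyrrole C2=C3 bond is the central alkene of the triene H2C=C(Br)–C3=C2–CH=CBr2, whose end carbons become indole C5 and C6; on heating, the s-cis,s-cis conformer should undergo thermal disrotatory 6π-electrocyclization to the 5,6-dihydroindole 15, and loss of HBr (H from C5, one Br from C6), taken up by K2CO3, aromatizes both rings and makes the sequence irreversible. The reaction type is the known thermal 6π-electrocyclization of 2,3-dialkenylpyrroles to indoles with eliminative aromatization, used here on a triene with a dibrominated terminus. The benzene ring is closed in the electrocyclic mode, by bond formation between the two triene termini C5 and C6 with disrotatory motion. No stereocentre arises, because C6 of 15 bears two identical bromines and C5 two hydrogens, so the sense of rotation is without consequence. The step needs loss of exactly one bromine and no loss of the C4 bromine: the geminal pair on C6 leaves one bromine behind whichever one departs, and the C4–Br bond stays on an sp2 carbon throughout and has no elimination pathway. The N-tosyl group lowers the aromatic stabilization that the pyrrole gives up in 15, and the insoluble, weakly basic K2CO3 in a non-polar solvent scavenges HBr without dehydrobrominating either bromoalkene to an alkyne before closure.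

Step 8
Reactants: 16 4,6-dibromo-2,3-bis(methylthio)-1-tosyl-1H-indole
Product: 17 4,6-dibromo-2,3-bis(methylthio)-1H-indole
Conditions: KOH, MeOH/THF/H2O, 50 °C
Reagents that add atoms: none
Why: Nucleophilic cleavage of the sulfonamide N–S bond by attack at sulfur should be fast because the dibrominated, thio-substituted indolide is a good leaving group, and aryl bromides and thioethers are inert to KOH at this temperature.

Compound list
1 | 3-bromo-1H-pyrrole-2-carbaldehyde | O=Cc1[nH]ccc1Br | starting material
2 | dimethyl disulfide | CSSC | starting material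
3 | 3-bromo-5-(methylthio)-1H-pyrrole-2-carbaldehyde | O=Cc1[nH]c(SC)cc1Br | intermediate (not isolated)
4 | 3-bromo-4,5-bis(methylthio)-1H-pyrrole-2-carbaldehyde | O=Cc1[nH]c(SC)c(SC)c1Br | intermediate
5 | p-toluenesulfonyl chloride | Cc1ccc(cc1)S(Cl)(=O)=O | starting material
6 | sodium 3-bromo-2-formyl-4,5-bis(methylthio)pyrrol-1-ide | [Na+].O=Cc1[n-]c(SC)c(SC)c1Br | intermediate (not isolated)
7 | 3-bromo-4,5-bis(methylthio)-1-tosyl-1H-pyrrole-2-carbaldehyde | O=Cc1c(Br)c(SC)c(SC)n1S(=O)(=O)c1ccc(C)cc1 | intermediate
8 | trimethylsilylacetylene | C#C[Si](C)(C)C | starting material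
9 | 4,5-bis(methylthio)-1-tosyl-3-[(trimethylsilyl)ethynyl]-1H-pyrrole-2-carbaldehyde | O=Cc1c(C#C[Si](C)(C)C)c(SC)c(SC)n1S(=O)(=O)c1ccc(C)cc1 | intermediate
10 | carbon tetrabromide | BrC(Br)(Br)Br | starting material
11 | 2-(2,2-dibromovinyl)-4,5-bis(methylthio)-1-tosyl-3-[(trimethylsilyl)ethynyl]-1H-pyrrole | BrC(Br)=Cc1c(C#C[Si](C)(C)C)c(SC)c(SC)n1S(=O)(=O)c1ccc(C)cc1 | intermediate
12 | 2-(2,2-dibromovinyl)-3-ethynyl-4,5-bis(methylthio)-1-tosyl-1H-pyrrole | BrC(Br)=Cc1c(C#C)c(SC)c(SC)n1S(=O)(=O)c1ccc(C)cc1 | intermediate
13 | hydrogen bromide | Br | starting material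
14 | 3-(1-bromovinyl)-2-(2,2-dibromovinyl)-4,5-bis(methylthio)-1-tosyl-1H-pyrrole | CSc1c(SC)n(S(=O)(=O)c2ccc(C)cc2)c(C=C(Br)Br)c1C(Br)=C | intermediate
15 | 4,6,6-tribromo-2,3-bis(methylthio)-1-tosyl-5,6-dihydro-1H-indole | CSC1=C(SC)N(S(=O)(=O)c2ccc(C)cc2)C2=CC(Br)(Br)CC(Br)=C12 | intermediate (not isolated)
16 | 4,6-dibromo-2,3-bis(methylthio)-1-tosyl-1H-indole | CSc1c(SC)n(S(=O)(=O)c2ccc(C)cc2)c2cc(Br)cc(Br)c12 | intermediate
17 | 4,6-dibromo-2,3-bis(methylthio)-1H-indole | CSc1[nH]c2cc(Br)cc(Br)c2c1SC | target

Total steps: 8. Longest linear sequence: 8 steps (1 → 17).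

Steps most likely to fail

1. Step 7. Ring closure may be too slow, because one bromine of the CBr2 terminus must turn inward in the transition state and both alkenyl groups are twisted out of the pyrrole plane by the flanking tosyl and methylthio groups. Polymerization of the bromoalkenes, dehydrobromination to alkynes or loss of the tosyl group could then overtake cyclization. The fallback gives up the benzannulation and uses known indole chemistry; it sets out from dimethyl disulfide 2 and comes back to the route at the target 17. Methanesulfenyl chloride is made from 2 and SO2Cl2 as in step 1 and added (2.2 equiv, CH2Cl2, −78 °C → rt) to purchased 4,6-dibromo-1H-indole F1. Electrophilic substitution at C3 should give 4,6-dibromo-3-(methylthio)-1H-indole F2. The second equivalent should then enter at C2 by ipso attack at C3 and 1,2-shift of a methylthio group, the known 2,3-bis-sulfenylation of indoles, giving 17 without a protecting group.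

2. Step 6. The addition may not stop cleanly at the vinyl bromide: a second HBr may add to give the geminal dibromide, a radical chain may give the anti-Markovnikov isomer, the cationic intermediate may be captured by the neighbouring dibromoalkene, or the acid may cause loss or migration of a methylthio group. The fallback replaces ionic addition by bromoboration and protodeboronation; it sets out from 12 and comes back at 14. 9-Bromo-9-borabicyclo[3.3.1]nonane (CH2Cl2, 0 °C) should add B–Br syn across the terminal alkyne with boron on the terminal carbon, giving (Z)-9-[2-bromo-2-(2-(2,2-dibromovinyl)-4,5-bis(methylthio)-1-tosyl-1H-pyrrol-3-yl)vinyl]-9-borabicyclo[3.3.1]nonane F3. Protonolysis of the C–B bond with AcOH should then give 14 without a free vinyl cation or a strong acid.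

3. Step 1. The second substitution, at C4 between bromine and the new methylthio group on a formyl-deactivated ring, may stall at the monosulfide, and the HCl formed may cause scrambling or loss of sulfur substituents. The fallback reverses the order of C–S and C–Br bond formation; it sets out from dimethyl disulfide 2 and comes back at 4. Purchased 1H-pyrrole-2-carbaldehyde F4 is treated with methanesulfenyl chloride (2.1 equiv, made from 2 as in step 1). The unhalogenated ring is more nucleophilic and should be sulfenylated through 5-(methylthio)-1H-pyrrole-2-carbaldehyde F5 to 4,5-bis(methylthio)-1H-pyrrole-2-carbaldehyde F6, in parallel with the known 4,5-dihalogenation of this aldehyde. Electrophilic bromination with NBS (THF, −78 °C) at C3, the only free ring position, should then give 4.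

Further compounds
F1 | step 7 | 4,6-dibromo-1H-indole | Brc1cc(Br)c2cc[nH]c2c1
F2 | step 7 | 4,6-dibromo-3-(methylthio)-1H-indole | CSc1c[nH]c2cc(Br)cc(Br)c12
F3 | step 6 | (Z)-9-[2-bromo-2-(2-(2,2-dibromovinyl)-4,5-bis(methylthio)-1-tosyl-1H-pyrrol-3-yl)vinyl]-9-borabicyclo[3.3.1]nonane | Br/C(=C\B1C2CCCC1CCC2)c1c(SC)c(SC)n(S(=O)(=O)c2ccc(C)cc2)c1C=C(Br)Br
F4 | step 1 | 1H-pyrrole-2-carbaldehyde | O=Cc1ccc[nH]1
F5 | step 1 | 5-(methylthio)-1H-pyrrole-2-carbaldehyde | O=Cc1ccc(SC)[nH]1
F6 | step 1 | 4,5-bis(methylthio)-1H-pyrrole-2-carbaldehyde | O=Cc1cc(SC)c(SC)[nH]1
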